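## The problem

The target 28 is a germacranolide. Its ten-membered carbocycle (C1–C10, germacrane numbering used throughout) is fused across C6–C7 to a butenolide, O–C12(=O)–C11=C7–C6, with an acetoxymethyl group (C13) on C11, a senecioyloxymethyl group (C14) on C10 and a methyl group (C15) on C4. The carbocycle carries a trans-2,3-oxirane, a 4,5-oxirane with cis ring bonds, the lactone oxygen at C6, an acetate at C8, an (S)-2-methyloxirane-2-carboxylate at C9 and a Z C1=C10 alkene. That makes seven ring stereocentres (2R,3S,4S,5S,6R,8R,9R) and one in the side chain. A ten-membered ring is the hardest carbocycle to close, so the closure belongs where the open chain has few rotatable bonds. Only C6, a bis-allylic carbinol, can be set by a general catalytic method on an open chain. C8 and C9 are neighbours and can be set together, and the four oxirane carbons follow from alkene geometry (2E, 4Z) and from the face the ring exposes, so C6 must control C8/C9 and these three must control the oxiranes. The vinyl oxiranes, the glycidic ester, the allylic esters that can migrate between O8, O9, O13 and O14, and the acidic butenolide hydrogen at C6 (more acidic while C7 bears a formyl group) exclude strong acid, strong base and low-valent metals late in the route. The opening feature is that C8 and C9 are adjacent carbinol carbons, each bound to an sp2 carbon (C7 of the butenolide, C10 of the C1=C10 alkene): both are reduced conjugated aldehydes, and C8–C9 is a pinacol bond.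

## Retrosynthesis

**28 ⇒ 27.** The four C–O bonds of the two oxiranes are cut first. Oxiranes would not survive the reducing metal of the ring closure or the acylations, and their trans (C2–C3) and cis (C4–C5) relationships are already encoded in a 2E,4Z-diene. Triene 27 has four fewer stereocentres. The forward step must epoxidise two of five alkenes: C1=C10 is deactivated by two allylic ester groups, and the senecioate and butenolide alkenes are conjugated to carbonyl groups. Oxygen must arrive on the outer ring face.

**27 ⇒ 26 ⇒ 25 ⇒ 21 ⇒ 20, with acid 23 from 22.** Three ester C–O bonds are cut: the senecioate at O14 (via alcohol 26 and silyl ether 25), the glycidic ester at O9 (acid 23, from commercial epoxy alcohol 22) and the acetate at O8 (21). The esters at O8 and O9 can only follow the step that creates these hydroxyls. O9 is capped directly after O8 so that the hydroxy acetate 21 does not live long enough for acetyl migration. The forward sequence must distinguish O8 from O9 in diol 20; the silyloxymethyl group on C10 shields O9.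

**20 ⇒ 19 (key).** The C8–C9 bond is cut to give dialdehyde 19. Neighbouring cuts were weighed:
- closure at C3–C4 by an intramolecular sp2–sp2 coupling would need C8 and C9 to be built on an open chain first;
- closure at an oxirane bond would need most stereocentres in place before the ring exists.

The pinacol cut removes the ring and two stereocentres at once and leaves an open chain with C6 as its only stereocentre. The butenolide, the Z,E,Z-triene and the two sp2-bound formyl groups leave few rotors. The forward reaction must couple head to head, give the trans (threo) diol and take its absolute sense from C6.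

**19 ⇒ 18 ⇒ 12 + 17.** Both formyl groups go back to primary allylic alcohols (18), because a formyl group on C7 labilises C6–H and the 10Z-dienal can isomerise; they are unveiled one step before use. The triene is then cut at C3–C4, an sp2–sp2 bond made with retention under neutral conditions. This gives two halves of similar size: butenolide iodide 12 (C4–C8, C11–C13, C15) and dienylstannane 17 (C1–C3, C9, C10, C14).

**17 ⇒ 15 + 16; 15 ⇒ 14 ⇒ 13 ⇒ 4.** The C1–C2 bond is cut to iodide 15 and the two-carbon distannane 16. The difficulty in 15 is to tell apart the two oxygenated methylene groups on C10 and to put C9 cis to C1's substituent. Adding silicon to C1 and a formyl carbon to C10 of alkyne 4, on the same side, solves both: C9 comes from the formyl group and C14 from the propargylic carbon (13). Reduction (14) and silicon–iodine exchange (15) follow.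

**12 ⇒ 10 ⇒ 9 ⇒ 8.** C8 is traced to a vinyl group, cleaved and reduced via aldehyde 11. The acetate at O13 is put on before the cleavage (10). The iodine on C4 is traced to a triethylsilyl group (9 from 8), because the C4 substituent has to pass through a Grignard step that an iodide might not survive.

**8 ⇒ 5.** The butenolide is opened at C7–C8, C11–C12 and the lactone C–O bond. Propargylic alcohol 5 already holds C6, C7, C11 and C13. Adding a vinyl group and a carboxyl carbon anti across C7≡C11, steered by the C6 alkoxide, closes the ring through intermediates 6 and 7. A titanium-mediated union of a butyne-1,4-diol derivative, an aldehyde and a one-carbon electrophile was considered and set aside. With a symmetric alkyne it leaves O8 and O13 identical; with an unsymmetric one it has no regiochemical control. Here the three carbons come from three different reagents.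

**5 ⇒ 3 + 4; 3 ⇒ 2 ⇒ 1.** The C6–C7 bond is cut to enal 3 and alkyne 4, so that a catalytic asymmetric alkynylation sets C6. Alkyne 4 thus serves twice (C13–C11–C7 here, C14–C10–C1 above). Enal 3 comes from alcohol 2, and 2 from butynol 1 by a trans-hydrosilylation that fixes the 4Z geometry.

## Roads not taken

Alternative 1: The C1–C6 segment is traced to an arene, and the cut assigns the C2–O and C3–O bonds to an enzyme. In the forward key step whole cells expressing toluene dioxygenase oxidise bromobenzene A1 to the cis-dihydrodiol A2, both C–O bonds on one face, leaving a bromodiene for later cleavage to an open chain.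
- Merits: two oxygenated stereocentres in absolute form from an achiral arene in one step; the cis-diol maps correctly onto the trans-oxirane after one inversion.
- Weak points: the step forms no skeletal bond of the ten-membered ring. The six-membered ring must still be cleaved and extended, and the C4 methyl group, the 4,5-oxirane, C6, the butenolide, C8/C9 and the ring closure remain open. The oxygen functions would be carried, protected, through most of the synthesis.
- Comparison: in fixing C2/C3 independently of any ring conformation this road is better than the chosen plan, which leaves both oxiranes to a late substrate-controlled epoxidation. Against this the chosen plan sets a key step that makes the ring and two stereocentres from a one-stereocentre precursor, and a longest sequence of 15 steps.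

Alternative 2: The cut is at C4–C5 and the C5–O bond of the 4,5-oxirane. In the forward key step a strong amide base forms the C5 enolate of a chloromethyl ketone, which adds to the C4 methyl ketone, and the alkoxide displaces chloride. This closes the ten-membered ring and the oxirane and gives the bis-epoxy ketone A3.
- Merits: ring and the most hindered oxirane carbon in one operation. Both oxiranes are in place before or at ring closure, so no late face selectivity is needed. In that respect it is better than the chosen plan.
- Weak points: an aldol addition to a ketone that closes a ten-membered ring is reversible and uphill. The base also threatens the acetates, the γ-hydrogens of the alkylidene ester and the C3 hydrogen next to the ketone, whose enolate can open the existing oxirane. C4 and C5 depend on a macrocyclic transition state. A3 still needs C6 reduction, lactonisation and exchange of two silyl ethers.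
- Comparison: the open-chain substrate of this closure carries four stereocentres and an oxirane, against one stereocentre in 19, and needs a strong base where the chosen closure is neutral. The chosen plan pays with the late epoxidation risk.

Alternative 3: The cut is the C2–C5 σ bond of a cis-fused cyclobutene. In the forward key step the bicyclic precursor is heated with a zinc Lewis acid. The four-membered ring opens in conrotatory fashion, the C2=C3 and C4=C5 π bonds form, and the four- and eight-membered rings merge into the Z,E,Z-cyclodecatrienone A4 with C8 and C9 already in place.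
- Merits: no entropic cost of a medium-ring closure, triene geometry set by orbital symmetry, C8/C9 made on a small ring by reliable methods. For the ring formation itself this road is probably safer than a pinacol macrocyclisation.
- Weak points: the bicyclic precursor needs a regiocontrolled [2+2] assembly that places the methyl group. A4 lacks C11, C12 and C13, so the whole butenolide with its tetrasubstituted alkene must be annulated onto a strained triene ketone. C6 would be set by a ketone reduction under macrocyclic control.
- Comparison: against the safer ring formation the chosen plan sets that all skeletal carbons and the finished butenolide are present before ring closure, with six steps after it.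

Key step: step 14

Assumption: in step 3 the (R,R) enantiomer of ProPhenol is taken to be the one that leads to (4S)-5; if the sense of induction is the opposite, (S,S)-ProPhenol is used and nothing else changes.

## Route

Step 1
Reactants: 1 but-2-yn-1-ol
Product: 2 (Z)-3-(triethylsilyl)but-2-en-1-ol
Conditions: Et3SiH, [Cp*Ru(MeCN)3]PF6 (1 mol%), CH2Cl2, 0 °C to rt
Reagents that add atoms: triethylsilane CC[SiH](CC)CC
Why: Ruthenium-catalysed trans-hydrosilylation of an internal propargylic alcohol: hydrogen and silicon add to opposite faces and silicon goes to the alkyne carbon remote from the hydroxyl, so silicon ends up cis to the carbinol carbon. This is the 4Z geometry, with silicon as a Grignard-stable placeholder for iodine.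

Step 2
Reactants: 2 (Z)-3-(triethylsilyl)but-2-en-1-ol
Product: 3 (Z)-3-(triethylsilyl)but-2-enal
Conditions: MnO2 (excess), CH2Cl2, rt; crude product used directly
Reagents that add atoms: none
Why: Allylic oxidation with MnO2 is neutral and stops at the aldehyde; the trisubstituted Z-alkene should not isomerise if the enal is not stored.

Step 3
Reactants: 3 (Z)-3-(triethylsilyl)but-2-enal; 4 tert-butyl(dimethyl)(prop-2-ynyloxy)silane
Product: 5 (4S,5Z)-1-[tert-butyl(dimethyl)silyl]oxy-6-(triethylsilyl)hept-5-en-2-yn-4-ol
Conditions: Me2Zn, (R,R)-ProPhenol (10 mol%), Ph3PO (20 mol%), toluene, 4 °C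
Reagents that add atoms: none
Why: Zinc–ProPhenol-catalysed asymmetric alkynylation of a conjugated aldehyde; the dinuclear zinc catalyst delivers the alkynyl group to one face of the formyl group and sets C6, the only stereocentre of the fragment, as S.

Step 4
Reactants: 5 (4S,5Z)-1-[tert-butyl(dimethyl)silyl]oxy-6-(triethylsilyl)hept-5-en-2-yn-4-ol
Product: 8 (5S)-4-ethenyl-3-(hydroxymethyl)-5-[(Z)-2-(triethylsilyl)prop-1-enyl]furan-2(5H)-one, via cyclic alkenylmagnesium alkoxide 6 (not isolated), via silyl-protected furanone 7 (not isolated)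
Conditions: CH2=CHMgCl (4 equiv), CuI (20 mol%), THF–toluene, −20 °C to rt; CO2 (1 atm), −20 °C to rt; 2 M HCl, THF–MeOH, rt
Reagents that add atoms: vinylmagnesium chloride C=C[Mg]Cl; carbon dioxide O=C=O
Why: Alkoxide-directed anti-carbomagnesiation of a 2-alkyn-1-ol: the C6 magnesium alkoxide steers vinyl to the near alkyne carbon (C7) and magnesium to C11 in the five-membered chelate 6. CO2 is therefore captured at C11 cis to the C6 oxygen, and acid closes the butenolide 7 and removes the primary silyl ether without touching C6. C13 comes from the alkyne, C8 from the Grignard reagent and C12 from CO2, so the two oxygenated methylene positions are never equivalent.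

Step 5
Reactants: 8 (5S)-4-ethenyl-3-(hydroxymethyl)-5-[(Z)-2-(triethylsilyl)prop-1-enyl]furan-2(5H)-one
Product: 9 (5S)-4-ethenyl-3-(hydroxymethyl)-5-[(Z)-2-iodoprop-1-enyl]furan-2(5H)-one
Conditions: N-iodosuccinimide (1.3 equiv), (CF3)2CHOH, 0 °C
Reagents that add atoms: N-iodosuccinimide O=C1CCC(=O)N1I
Why: Ipso-iododesilylation of a vinylsilane in hexafluoroisopropanol goes with retention and gives the Z-iodoalkene; the electron-poor vinylbutenolide diene is far less nucleophilic than the silyl-substituted alkene.

Step 6
Reactants: 9 (5S)-4-ethenyl-3-(hydroxymethyl)-5-[(Z)-2-iodoprop-1-enyl]furan-2(5H)-one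
Product: 10 [(5S)-4-ethenyl-5-[(Z)-2-iodoprop-1-enyl]-2-oxo-2,5-dihydrofuran-3-yl]methyl acetate
Conditions: Ac2O, pyridine, CH2Cl2, 0 °C to rt
Reagents that add atoms: acetic anhydride CC(=O)OC(C)=O
Why: Plain acetylation of the primary alcohol installs the C13 acetate of the target; pyridine is too weak a base to enolise the butenolide at C6.

Step 7
Reactants: 10 [(5S)-4-ethenyl-5-[(Z)-2-iodoprop-1-enyl]-2-oxo-2,5-dihydrofuran-3-yl]methyl acetate
Product: 12 [(5S)-4-(hydroxymethyl)-5-[(Z)-2-iodoprop-1-enyl]-2-oxo-2,5-dihydrofuran-3-yl]methyl acetate, via formyl butenolide 11 (not isolated)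
Conditions: OsO4 (2 mol%), NaIO4 (3 equiv), dioxane–H2O, 0 °C to rt; then NaBH4, CeCl3·7H2O, MeOH, −78 °C
Reagents that add atoms: osmium tetroxide O=[Os](=O)(=O)=O; sodium periodate [Na+].[O-]I(=O)(=O)=O
Why: Lemieux–Johnson cleavage takes the terminal vinyl group, the only alkene that is neither tetrasubstituted and conjugated to the lactone carbonyl nor deactivated by iodine. The formyl butenolide 11 is reduced at once under Luche conditions (1,2-selective, acetate untouched) so that C6–H does not stay next to a formyl group.

Step 8
Reactants: 4 tert-butyl(dimethyl)(prop-2-ynyloxy)silane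
Product: 13 (Z)-2-[[tert-butyl(dimethyl)silyl]oxymethyl]-3-[dimethyl(phenyl)silyl]prop-2-enal
Conditions: PhMe2SiH, CO (1 atm), Rh2(O2CC3F7)4 (0.5 mol%), CH2Cl2, 0 °C to rt, slow addition of 4
Reagents that add atoms: dimethyl(phenyl)silane C[SiH](C)c1ccccc1; carbon monoxide [C-]#[O+]
Why: Rhodium-catalysed silylformylation of a terminal alkyne: silicon adds to the terminal carbon (C1) and the formyl carbon (C9) to the internal carbon (C10) on the same side. This puts C9 cis to the future C1–C2 bond and distinguishes C9 (from CO) from C14 (the propargylic carbon).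

Step 9
Reactants: 13 (Z)-2-[[tert-butyl(dimethyl)silyl]oxymethyl]-3-[dimethyl(phenyl)silyl]prop-2-enal
Product: 14 (E)-2-[[tert-butyl(dimethyl)silyl]oxymethyl]-3-[dimethyl(phenyl)silyl]prop-2-en-1-ol
Conditions: NaBH4, MeOH, 0 °C
Reagents that add atoms: none
Why: 1,2-Reduction of the enal by borohydride; the alkene geometry is unchanged (silicon stays cis to the new hydroxymethyl group; the descriptor changes only because the silyloxymethyl group now ranks higher).

Step 10
Reactants: 14 (E)-2-[[tert-butyl(dimethyl)silyl]oxymethyl]-3-[dimethyl(phenyl)silyl]prop-2-en-1-ol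
Product: 15 (E)-2-[[tert-butyl(dimethyl)silyl]oxymethyl]-3-iodoprop-2-en-1-ol
Conditions: N-iodosuccinimide (1.3 equiv), (CF3)2CHOH, 0 °C
Reagents that add atoms: N-iodosuccinimide O=C1CCC(=O)N1I
Why: Ipso-iododesilylation with retention, as in step 5; iodine stays cis to the free hydroxymethyl group (C9).

Step 11
Reactants: 15 (E)-2-[[tert-butyl(dimethyl)silyl]oxymethyl]-3-iodoprop-2-en-1-ol; 16 (E)-1,2-bis(tributylstannyl)ethene
Product: 17 (2E,4E)-2-[[tert-butyl(dimethyl)silyl]oxymethyl]-5-(tributylstannyl)penta-2,4-dien-1-ol
Conditions: 16 (3 equiv), PdCl2(MeCN)2 (5 mol%), DMF, rt, dark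
Reagents that add atoms: none
Why: Stille coupling of a vinyl iodide with an excess of the distannane, so that only one tin is used; both alkene geometries are retained, giving the C1–C2 bond and a 2E-dienylstannane with C9 still cis to C2.

Step 12
Reactants: 12 [(5S)-4-(hydroxymethyl)-5-[(Z)-2-iodoprop-1-enyl]-2-oxo-2,5-dihydrofuran-3-yl]methyl acetate; 17 (2E,4E)-2-[[tert-butyl(dimethyl)silyl]oxymethyl]-5-(tributylstannyl)penta-2,4-dien-1-ol
Product: 18 [(5S)-5-[(1Z,3E,5E)-7-[tert-butyl(dimethyl)silyl]oxy-6-(hydroxymethyl)-2-methylhepta-1,3,5-trienyl]-4-(hydroxymethyl)-2-oxo-2,5-dihydrofuran-3-yl]methyl acetate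
Conditions: Pd2(dba)3 (5 mol%), AsPh3 (40 mol%), N-methylpyrrolidone, rt, dark
Reagents that add atoms: none
Why: Stille coupling under neutral, ligand-accelerated conditions joins C3 to C4 with retention at both partners and completes the Z,E,Z-triene. No base is present, so C6 and the acetate are safe, and the tetrasubstituted allylic acetate should ionise far more slowly than the vinyl iodide adds to zerovalent palladium.

Step 13
Reactants: 18 [(5S)-5-[(1Z,3E,5E)-7-[tert-butyl(dimethyl)silyl]oxy-6-(hydroxymethyl)-2-methylhepta-1,3,5-trienyl]-4-(hydroxymethyl)-2-oxo-2,5-dihydrofuran-3-yl]methyl acetate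
Product: 19 [(5S)-5-[(1Z,3E,5Z)-7-[tert-butyl(dimethyl)silyl]oxy-6-formyl-2-methylhepta-1,3,5-trienyl]-4-formyl-2-oxo-2,5-dihydrofuran-3-yl]methyl acetate
Conditions: Dess–Martin periodinane (3 equiv), NaHCO3, CH2Cl2, 0 °C, dark; used at once
Reagents that add atoms: none
Why: Dess–Martin oxidation converts both primary allylic alcohols to aldehydes under buffered, non-basic conditions without touching alkene geometry. Compound 19 is not stored because the C7 formyl group makes C6–H acidic and the 10Z-dienal can equilibrate with its 2H-pyran valence isomer.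

Step 14
Reactants: 19 [(5S)-5-[(1Z,3E,5Z)-7-[tert-butyl(dimethyl)silyl]oxy-6-formyl-2-methylhepta-1,3,5-trienyl]-4-formyl-2-oxo-2,5-dihydrofuran-3-yl]methyl acetate
Product: 20 (6S,8R,9R)-13-acetoxy-14-[tert-butyl(dimethyl)silyl]oxy-8,9-dihydroxygermacra-1(10)Z,2E,4Z,7(11)-tetraen-12,6-olide
Conditions: Cp2TiCl2 (3 equiv), Mn dust (8 equiv), degassed THF, rt; 19 added over 8 h (final 2 mM), rt; aq. NH4Cl
Reagents that add atoms: none
Why: Cp2TiCl (trivalent titanium, formed from Cp2TiCl2 and Mn) binds each formyl oxygen and transfers one electron, giving two O-titanated allylic radicals that combine head to head at C8 and C9; hydrolysis of the titanium diolate gives 20. The closest known reaction types are the threo-selective Cp2TiCl pinacol coupling of conjugated aldehydes and the low-valent titanium pinacol macrocyclisation of dialdehydes. The ten-membered carbocycle closes by intramolecular radical–radical combination in which both new carbinol carbons become ring members, and slow addition keeps the monomer dilute. C8: the formyl group on C7 is held s-trans (oxygen towards C6, hydrogen towards the C13 methylene) and C9 can only arrive on the butenolide face that carries the C5 chain, which should give 8R. C9: the two bulky Cp2ClTi–O groups stay anti across the forming bond, which in the ring means a trans (threo) diol, hence 9R. The step needs head-to-head coupling (favoured by the spin density and the titanium at the oxygen-bearing carbons) and ring closure over oligomerisation (helped by the few rotatable bonds between the butenolide and the Z,E,Z-triene). Esters, the lactone, the silyl ether and the alkenes are inert to Cp2TiCl, and the substrate has no oxirane or saturated carbonyl group.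

Step 15
Reactants: 20 (6S,8R,9R)-13-acetoxy-14-[tert-butyl(dimethyl)silyl]oxy-8,9-dihydroxygermacra-1(10)Z,2E,4Z,7(11)-tetraen-12,6-olide
Product: 21 (6S,8R,9R)-8,13-diacetoxy-14-[tert-butyl(dimethyl)silyl]oxy-9-hydroxygermacra-1(10)Z,2E,4Z,7(11)-tetraen-12,6-olide
Conditions: Ac2O (1.1 equiv), 2,4,6-collidine, CH2Cl2, −40 to 0 °C
Reagents that add atoms: acetic anhydride CC(=O)OC(C)=O
Why: Acylation with one equivalent of anhydride at low temperature; O8 should react first because O9 lies between C8 and C10 with its bulky silyloxymethyl group, and the weak base limits 1,2-acetyl migration.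

Step 16
Reactants: 22 (R)-(2-methyloxiran-2-yl)methanol
Product: 23 (S)-2-methyloxirane-2-carboxylic acid
Conditions: TEMPO (0.2 equiv), PhI(OAc)2 (2.2 equiv), MeCN–H2O, rt
Reagents that add atoms: water O
Why: Oxoammonium oxidation of a primary alcohol to the acid in aqueous acetonitrile leaves the oxirane intact; the stereocentre is not touched and its descriptor changes from R to S only because the carboxyl group outranks the ring methylene.

Step 17
Reactants: 21 (6S,8R,9R)-8,13-diacetoxy-14-[tert-butyl(dimethyl)silyl]oxy-9-hydroxygermacra-1(10)Z,2E,4Z,7(11)-tetraen-12,6-olide; 23 (S)-2-methyloxirane-2-carboxylic acid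
Product: 25 (6S,8R,9R)-8,13-diacetoxy-14-[tert-butyl(dimethyl)silyl]oxy-9-[(2S)-2-methyloxirane-2-carbonyl]oxygermacra-1(10)Z,2E,4Z,7(11)-tetraen-12,6-olide, via mixed Yamaguchi anhydride 24 (not isolated)
Conditions: 23, 2,4,6-Cl3C6H2COCl, Et3N, toluene, rt; then 21, DMAP, toluene, rt
Reagents that add atoms: none
Why: Yamaguchi esterification through the mixed anhydride 24 acylates the hindered allylic C9 hydroxyl; the quaternary α-carbon of the acid cannot epimerise, and capping O9 ends the risk of acetyl migration.

Step 18
Reactants: 25 (6S,8R,9R)-8,13-diacetoxy-14-[tert-butyl(dimethyl)silyl]oxy-9-[(2S)-2-methyloxirane-2-carbonyl]oxygermacra-1(10)Z,2E,4Z,7(11)-tetraen-12,6-olide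
Product: 26 (6S,8R,9R)-8,13-diacetoxy-14-hydroxy-9-[(2S)-2-methyloxirane-2-carbonyl]oxygermacra-1(10)Z,2E,4Z,7(11)-tetraen-12,6-olide
Conditions: HF·pyridine, pyridine, THF, 0 °C
Reagents that add atoms: none
Why: Buffered HF·pyridine removes the primary allylic silyl ether; the acetates, the electron-poor glycidic ester and the triene should tolerate these conditions.

Step 19
Reactants: 26 (6S,8R,9R)-8,13-diacetoxy-14-hydroxy-9-[(2S)-2-methyloxirane-2-carbonyl]oxygermacra-1(10)Z,2E,4Z,7(11)-tetraen-12,6-olide
Product: 27 (6S,8R,9R)-8,13-diacetoxy-9-[(2S)-2-methyloxirane-2-carbonyl]oxy-14-(3-methylbut-2-enoyl)oxygermacra-1(10)Z,2E,4Z,7(11)-tetraen-12,6-olide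
Conditions: Me2C=CHCO2H, EDC·HCl, DMAP (cat.), CH2Cl2, 0 °C to rt
Reagents that add atoms: 3-methylbut-2-enoic acid CC(C)=CC(O)=O
Why: Steglich esterification of the primary alcohol; with only catalytic DMAP and no stronger base the senecioate should not slip to its β,γ-unsaturated isomer.

Step 20
Reactants: 27 (6S,8R,9R)-8,13-diacetoxy-9-[(2S)-2-methyloxirane-2-carbonyl]oxy-14-(3-methylbut-2-enoyl)oxygermacra-1(10)Z,2E,4Z,7(11)-tetraen-12,6-olide
Product: 28 (2R,3S,4S,5S,6R,8R,9R)-8,13-diacetoxy-2,3:4,5-diepoxy-9-[(2S)-2-methyloxirane-2-carbonyl]oxy-14-(3-methylbut-2-enoyl)oxygermacra-1(10)Z,7(11)-dien-12,6-olide (CNP0279449.1)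
Conditions: dimethyldioxirane (2.5 equiv), acetone, −20 to 0 °C
Reagents that add atoms: dimethyldioxirane CC1(C)OO1
Why: Epoxidation by a neutral dioxirane transfers oxygen stereospecifically, so the 2E alkene gives the trans- and the 4Z alkene the cis-oxirane; the C1=C10 alkene (two allylic ester groups), the senecioate and the butenolide are electron-poor and should react last. The face at each alkene is set by attack from outside the ring on the conformation fixed by C6, C8 and C9, which is expected, but not secured, to give 2R,3S,4S,5S.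

## Compound list

1 | but-2-yn-1-ol | CC#CCO | starting material
2 | (Z)-3-(triethylsilyl)but-2-en-1-ol | OC/C=C(C)\[Si](CC)(CC)CC | intermediate
3 | (Z)-3-(triethylsilyl)but-2-enal | O=C/C=C(C)\[Si](CC)(CC)CC | intermediate
4 | tert-butyl(dimethyl)(prop-2-ynyloxy)silane | C#CCO[Si](C)(C)C(C)(C)C | starting material
5 | (4S,5Z)-1-[tert-butyl(dimethyl)silyl]oxy-6-(triethylsilyl)hept-5-en-2-yn-4-ol | CC(C)(C)[Si](C)(C)OCC#C[C@@H](O)/C=C(C)\[Si](CC)(CC)CC | intermediate
6 | cyclic alkenylmagnesium alkoxide: (5S)-3-[[tert-butyl(dimethyl)silyl]oxymethyl]-4-ethenyl-5-[(Z)-2-(triethylsilyl)prop-1-enyl]-2,5-dihydro-1,2-oxamagnesole | CC(C)(C)[Si](C)(C)OCC1=C(C=C)[C@H](/C=C(C)\[Si](CC)(CC)CC)O[Mg]1 | intermediate (not isolated)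
7 | (5S)-3-[[tert-butyl(dimethyl)silyl]oxymethyl]-4-ethenyl-5-[(Z)-2-(triethylsilyl)prop-1-enyl]furan-2(5H)-one | CC(C)(C)[Si](C)(C)OCC1=C(C=C)[C@H](/C=C(C)\[Si](CC)(CC)CC)OC1=O | intermediate (not isolated)
8 | (5S)-4-ethenyl-3-(hydroxymethyl)-5-[(Z)-2-(triethylsilyl)prop-1-enyl]furan-2(5H)-one | OCC1=C(C=C)[C@H](/C=C(C)\[Si](CC)(CC)CC)OC1=O | intermediate
9 | (5S)-4-ethenyl-3-(hydroxymethyl)-5-[(Z)-2-iodoprop-1-enyl]furan-2(5H)-one | OCC1=C(C=C)[C@H](/C=C(C)\I)OC1=O | intermediate
10 | [(5S)-4-ethenyl-5-[(Z)-2-iodoprop-1-enyl]-2-oxo-2,5-dihydrofuran-3-yl]methyl acetate | CC(=O)OCC1=C(C=C)[C@H](/C=C(C)\I)OC1=O | intermediate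
11 | [(5S)-4-formyl-5-[(Z)-2-iodoprop-1-enyl]-2-oxo-2,5-dihydrofuran-3-yl]methyl acetate | CC(=O)OCC1=C(C=O)[C@H](/C=C(C)\I)OC1=O | intermediate (not isolated)
12 | [(5S)-4-(hydroxymethyl)-5-[(Z)-2-iodoprop-1-enyl]-2-oxo-2,5-dihydrofuran-3-yl]methyl acetate | CC(=O)OCC1=C(CO)[C@H](/C=C(C)\I)OC1=O | intermediate
13 | (Z)-2-[[tert-butyl(dimethyl)silyl]oxymethyl]-3-[dimethyl(phenyl)silyl]prop-2-enal | O=C/C(CO[Si](C)(C)C(C)(C)C)=C\[Si](C)(C)c1ccccc1 | intermediate
14 | (E)-2-[[tert-butyl(dimethyl)silyl]oxymethyl]-3-[dimethyl(phenyl)silyl]prop-2-en-1-ol (silicon cis to CH2OH) | OC/C(CO[Si](C)(C)C(C)(C)C)=C\[Si](C)(C)c1ccccc1 | intermediate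
15 | (E)-2-[[tert-butyl(dimethyl)silyl]oxymethyl]-3-iodoprop-2-en-1-ol (iodine cis to CH2OH) | OC/C(CO[Si](C)(C)C(C)(C)C)=C\I | intermediate
16 | (E)-1,2-bis(tributylstannyl)ethene | CCCC[Sn](CCCC)(CCCC)/C=C/[Sn](CCCC)(CCCC)CCCC | starting material
17 | (2E,4E)-2-[[tert-butyl(dimethyl)silyl]oxymethyl]-5-(tributylstannyl)penta-2,4-dien-1-ol | OC/C(CO[Si](C)(C)C(C)(C)C)=C\C=C\[Sn](CCCC)(CCCC)CCCC | intermediate
18 | [(5S)-5-[(1Z,3E,5E)-7-[tert-butyl(dimethyl)silyl]oxy-6-(hydroxymethyl)-2-methylhepta-1,3,5-trienyl]-4-(hydroxymethyl)-2-oxo-2,5-dihydrofuran-3-yl]methyl acetate | CC(=O)OCC1=C(CO)[C@H](/C=C(C)\C=C\C=C(/CO)CO[Si](C)(C)C(C)(C)C)OC1=O | intermediate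
19 | [(5S)-5-[(1Z,3E,5Z)-7-[tert-butyl(dimethyl)silyl]oxy-6-formyl-2-methylhepta-1,3,5-trienyl]-4-formyl-2-oxo-2,5-dihydrofuran-3-yl]methyl acetate | CC(=O)OCC1=C(C=O)[C@H](/C=C(C)\C=C\C=C(/C=O)CO[Si](C)(C)C(C)(C)C)OC1=O | intermediate
20 | (6S,8R,9R)-13-acetoxy-14-[tert-butyl(dimethyl)silyl]oxy-8,9-dihydroxygermacra-1(10)Z,2E,4Z,7(11)-tetraen-12,6-olide | CC(=O)OCC1=C2[C@@H](O)[C@H](O)/C(CO[Si](C)(C)C(C)(C)C)=C\C=C\C(C)=C/[C@@H]2OC1=O | intermediate
21 | (6S,8R,9R)-8,13-diacetoxy-14-[tert-butyl(dimethyl)silyl]oxy-9-hydroxygermacra-1(10)Z,2E,4Z,7(11)-tetraen-12,6-olide | CC(=O)OCC1=C2[C@@H](OC(C)=O)[C@H](O)/C(CO[Si](C)(C)C(C)(C)C)=C\C=C\C(C)=C/[C@@H]2OC1=O | intermediate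
22 | (R)-(2-methyloxiran-2-yl)methanol | OC[C@]1(C)CO1 | starting material
23 | (S)-2-methyloxirane-2-carboxylic acid | OC(=O)[C@]1(C)CO1 | intermediate
24 | (S)-2-methyloxirane-2-carboxylic 2,4,6-trichlorobenzoic anhydride | O=C(OC(=O)[C@]1(C)CO1)c1c(Cl)cc(Cl)cc1Cl | intermediate (not isolated)
25 | (6S,8R,9R)-8,13-diacetoxy-14-[tert-butyl(dimethyl)silyl]oxy-9-[(2S)-2-methyloxirane-2-carbonyl]oxygermacra-1(10)Z,2E,4Z,7(11)-tetraen-12,6-olide | CC(=O)OCC1=C2[C@@H](OC(C)=O)[C@H](OC(=O)[C@]3(C)CO3)/C(CO[Si](C)(C)C(C)(C)C)=C\C=C\C(C)=C/[C@@H]2OC1=O | intermediate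
26 | (6S,8R,9R)-8,13-diacetoxy-14-hydroxy-9-[(2S)-2-methyloxirane-2-carbonyl]oxygermacra-1(10)Z,2E,4Z,7(11)-tetraen-12,6-olide | CC(=O)OCC1=C2[C@@H](OC(C)=O)[C@H](OC(=O)[C@]3(C)CO3)/C(CO)=C\C=C\C(C)=C/[C@@H]2OC1=O | intermediate
27 | (6S,8R,9R)-8,13-diacetoxy-9-[(2S)-2-methyloxirane-2-carbonyl]oxy-14-(3-methylbut-2-enoyl)oxygermacra-1(10)Z,2E,4Z,7(11)-tetraen-12,6-olide | CC(=O)OCC1=C2[C@@H](OC(C)=O)[C@H](OC(=O)[C@]3(C)CO3)/C(COC(=O)C=C(C)C)=C\C=C\C(C)=C/[C@@H]2OC1=O | intermediate
28 | (2R,3S,4S,5S,6R,8R,9R)-8,13-diacetoxy-2,3:4,5-diepoxy-9-[(2S)-2-methyloxirane-2-carbonyl]oxy-14-(3-methylbut-2-enoyl)oxygermacra-1(10)Z,7(11)-dien-12,6-olide (CNP0279449.1) | CC(=O)OCC1=C2[C@@H](OC(C)=O)[C@H](OC(=O)[C@]3(C)CO3)/C(COC(=O)C=C(C)C)=C\[C@H]3O[C@@H]3[C@@]3(C)O[C@H]3[C@@H]2OC1=O | target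

## Step count and least certain steps

Total step count: 20. Longest linear sequence: 15 steps (steps 1–7, 12–15, 17–20). Steps 8–11 and step 16 are side branches.

**Step 14 (key step).** Most likely failure: intermolecular coupling or simple reduction of the aldehydes outruns closure of the strained ten-membered ring, and the relay from C6 does not fully separate the two trans-diols. The two ketyl radicals are formed independently, and only the chain fold carries the stereochemical information. Fallback, setting out from 19 and coming back at 20: the same bond is closed on McMurry-type heterogeneous low-valent titanium (TiCl3(DME)1.5, Zn–Cu, DME, low temperature, stopped at the diol). Here both oxygens are anchored to the metal surface before the carbons join, a template mechanism that is established for ten-membered trans-diols. Diol isomers other than 20 are separated and cleaved with NaIO4 back to 19, so the material is recycled through the closure. No new compound arises.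

**Step 4.** Most likely failure: slow or incomplete carbometalation of the internal alkyne, and loss of silanolate from the alkenylmagnesium (allene formation), because magnesium sits β to a silyloxy group and internal 2-alkyn-1-ols add Grignard reagents reluctantly. Fallback, setting out from 3 and coming back at 8: the butenolide is built by syn-carbocupration of an ynoate.
- Enal 3 is alkynylated with methyl propiolate under the zinc–ProPhenol conditions of step 3 to methyl (4S,5Z)-4-hydroxy-6-(triethylsilyl)hept-5-en-2-ynoate F1.
- Lithium divinylcuprate (CH2=CH)2CuLi adds syn across the ynoate at −78 °C, the α-cuprio enoate is quenched with iodine, and the hydroxy ester lactonises to (5S)-4-ethenyl-3-iodo-5-[(Z)-2-(triethylsilyl)prop-1-enyl]furan-2(5H)-one F2.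
- Stille coupling of F2 with Bu3SnCH2OH (Pd(PPh3)4, dioxane, 80 °C) places C13 as the hydroxymethyl group and gives 8.

**Step 15.** Most likely failure: poor discrimination between O8 and O9, and acetyl migration between them, because both are secondary allylic hydroxyls on adjacent carbons. Fallback, setting out from 20 and coming back at 27: O9 and O14 are tied together so that only O8 is free.
- HF·pyridine converts 20 into the triol (6S,8R,9R)-13-acetoxy-8,9,14-trihydroxygermacra-1(10)Z,2E,4Z,7(11)-tetraen-12,6-olide F3.
- tBu2Si(OTf)2 and 2,6-lutidine close the six-membered silylene on the 1,3-diol, giving the 9,14-O-(di-tert-butylsilylene) derivative F4.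
- Ac2O, pyridine and DMAP give the 8-O-acetyl-9,14-O-(di-tert-butylsilylene) derivative F5.
- HF·pyridine frees the 8-O-acetyl-9,14-diol F6.
- Steglich acylation of the primary hydroxyl with 3-methylbut-2-enoic acid gives the 8-O-acetyl-14-O-(3-methylbut-2-enoyl)-9-ol F7.
- Yamaguchi esterification of F7 with 23 gives 27.

**Step 20.** Most likely failure: poor facial selectivity at one of the two alkenes, or competing oxidation of C1=C10, because the selectivity rests on the ring conformation and on a modest electronic bias. Fallback, setting out from 27 and coming back at 28: control is moved to the reagent and the two alkenes are taken one at a time by Shi epoxidation (fructose-derived ketone, KHSO5, buffered MeCN–dimethoxymethane–water, 0 °C). For each alkene the ketone enantiomer (from D- or L-fructose) is chosen by the spiro transition-state model. The trisubstituted C4=C5 alkene reacts first to the 4,5-monoepoxide (4R,5S,6R,8R,9R)-8,13-diacetoxy-4,5-epoxy-9-[(2S)-2-methyloxirane-2-carbonyl]oxy-14-(3-methylbut-2-enoyl)oxygermacra-1(10)Z,2E,7(11)-trien-12,6-olide F8, and the trans C2=C3 alkene of F8 is epoxidised in a second run to 28.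

## Further compounds

F0 | step 14 | none | none
F1 | step 4 | methyl (4S,5Z)-4-hydroxy-6-(triethylsilyl)hept-5-en-2-ynoate | COC(=O)C#C[C@@H](O)/C=C(C)\[Si](CC)(CC)CC
F2 | step 4 | (5S)-4-ethenyl-3-iodo-5-[(Z)-2-(triethylsilyl)prop-1-enyl]furan-2(5H)-one | IC1=C(C=C)[C@H](/C=C(C)\[Si](CC)(CC)CC)OC1=O
F3 | step 15 | (6S,8R,9R)-13-acetoxy-8,9,14-trihydroxygermacra-1(10)Z,2E,4Z,7(11)-tetraen-12,6-olide | CC(=O)OCC1=C2[C@@H](O)[C@H](O)/C(CO)=C\C=C\C(C)=C/[C@@H]2OC1=O
F4 | step 15 | (6S,8R,9R)-13-acetoxy-9,14-O-(di-tert-butylsilylene)-8-hydroxygermacra-1(10)Z,2E,4Z,7(11)-tetraen-12,6-olide | CC(=O)OCC1=C2[C@@H](O)[C@@H]3O[Si](C(C)(C)C)(C(C)(C)C)OC\C3=C\C=C\C(C)=C/[C@@H]2OC1=O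
F5 | step 15 | (6S,8R,9R)-8,13-diacetoxy-9,14-O-(di-tert-butylsilylene)germacra-1(10)Z,2E,4Z,7(11)-tetraen-12,6-olide | CC(=O)OCC1=C2[C@@H](OC(C)=O)[C@@H]3O[Si](C(C)(C)C)(C(C)(C)C)OC\C3=C\C=C\C(C)=C/[C@@H]2OC1=O
F6 | step 15 | (6S,8R,9R)-8,13-diacetoxy-9,14-dihydroxygermacra-1(10)Z,2E,4Z,7(11)-tetraen-12,6-olide | CC(=O)OCC1=C2[C@@H](OC(C)=O)[C@H](O)/C(CO)=C\C=C\C(C)=C/[C@@H]2OC1=O
F7 | step 15 | (6S,8R,9R)-8,13-diacetoxy-9-hydroxy-14-(3-methylbut-2-enoyl)oxygermacra-1(10)Z,2E,4Z,7(11)-tetraen-12,6-olide | CC(=O)OCC1=C2[C@@H](OC(C)=O)[C@H](O)/C(COC(=O)C=C(C)C)=C\C=C\C(C)=C/[C@@H]2OC1=O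
F8 | step 20 | (4R,5S,6R,8R,9R)-8,13-diacetoxy-4,5-epoxy-9-[(2S)-2-methyloxirane-2-carbonyl]oxy-14-(3-methylbut-2-enoyl)oxygermacra-1(10)Z,2E,7(11)-trien-12,6-olide | CC(=O)OCC1=C2[C@@H](OC(C)=O)[C@H](OC(=O)[C@]3(C)CO3)/C(COC(=O)C=C(C)C)=C\C=C\[C@@]3(C)O[C@H]3[C@@H]2OC1=O
A1 | alternative 1 | bromobenzene | Brc1ccccc1
A2 | alternative 1 | (1S,2S)-3-bromocyclohexa-3,5-diene-1,2-diol | BrC1=CC=C[C@H](O)[C@@H]1O
A3 | alternative 2 | ten-membered bis-epoxy C6 ketone with the seco ester (Darzens product) | COC(=O)/C(COC(C)=O)=C1/[C@@H](OC(C)=O)[C@H](O[Si](C)(C)C(C)(C)C)/C(CO[Si](C)(C)C(C)(C)C)=C\[C@H]2O[C@@H]2[C@@]2(C)O[C@H]2C1=O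
A4 | alternative 3 | Z,E,Z-cyclodecatrienone with the C8/C9 acetonide | C1[C@H]2OC(C)(C)O[C@@H]2/C(CO[Si](C)(C)C(C)(C)C)=C\C=C\C(C)=C/C1=O
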